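## Retrosynthetic overview

1. Numbering used throughout (daucane): ring A is the cyclopentane C1–C5 (C1 quaternary with methyl, C2 angeloyloxy, C4 carbinol with isopropyl, C5 ring-fusion CH); ring B is the cycloheptene C5–C10 plus C1 (C6 aroyloxy, C8(CH3)=C9).
2. Endgame: the two silyl ethers (C4 oxygen, phenol) come off last, after the C2–O angelate bond is made by esterifying the only free hydroxyl of the cascade product.
3. Key disconnection: C1–C5 and C6–C7 are cut together, which opens ring A and ring B at once to an acyclic epoxy enol ester allyl sulfone; forward, one titanocene radical cascade closes ring A first (5-exo) and ring B second (7-endo).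
4. Enabling feature: quaternary C1 is vicinal to oxygen-bearing C2 (a C1–C2 epoxide gives the C1 radical and the C2 hydroxyl), C6 already carries the aroyloxy oxygen (a C5=C6 enol ester relays the radical and leaves the ester in place), and C7 is allylic to the ring-B C8=C9 bond (a sulfonyl group on C9 makes C7 the acceptor and is lost as that bond forms).
5. The acyclic chain comes from C3–C4 (Seebach alkylation, sets C4), C9–C10 (sulfone alkylation), C5≡C6 (one-carbon homologation), the C1–C2 epoxide (Shi, sets C2) and C6–O (ruthenium-catalysed addition of the aryl acid to the alkyne).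

Key step: step 10

Remark on the chemistry: the sulfone-bearing carbon (future C9) is carried as a mixture of epimers and left undefined in the SMILES, because it becomes sp2 in step 10; the enol ester geometry is erased there as well.

## Route

Step 1
Reactants: 1 (2R)-2-hydroxy-3-methylbutanoic acid; 2 pivalaldehyde
Product: 3 (2R,5R)-2-tert-butyl-5-(propan-2-yl)-1,3-dioxolan-4-one (cis)
Conditions: 2 (1.5 equiv), TsOH·H2O (cat.), H2SO4 (cat.), pentane, reflux, Dean–Stark; cis isomer purified by crystallisation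
Reagents that add atoms: none
Why: Acid-catalysed acetalisation of the α-hydroxy acid (first stage of Seebach's self-regeneration of stereocentres), in which the cis-dioxolanone should predominate and stores the chirality of 1 in the new acetal centre.

Step 2
Reactants: 3 (2R,5R)-2-tert-butyl-5-(propan-2-yl)-1,3-dioxolan-4-one; 4 (2E)-1,4-dibromo-2-methylbut-2-ene
Product: 6 (2R,5R)-5-[(2E)-4-bromo-3-methylbut-2-en-1-yl]-2-tert-butyl-5-(propan-2-yl)-1,3-dioxolan-4-one, via lithium enolate 5 (not isolated)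
Conditions: LiN(iPr)2 (1.1 equiv), THF, −78 °C; enolate cannulated into 4 (3 equiv), THF/DMPU, −78 → −30 °C
Reagents that add atoms: none
Why: Seebach enolate alkylation in which the electrophile enters anti to the tert-butyl group, so C4 is set as (R) with overall retention, and SN2 attack should favour the CH2Br remote from the vinylic methyl (the γ,γ-disubstituted, more reactive allylic terminus), leaving the second allylic bromide for step 4.

Step 3
Reactants: 7 3-chloro-2-methylprop-1-ene; 8 sodium benzenesulfinate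
Product: 9 [(2-methylprop-2-en-1-yl)sulfonyl]benzene (methallyl phenyl sulfone)
Conditions: NaI (cat.), DMF, 60 °C
Reagents that add atoms: none
Why: SN2 S-alkylation of the sulfinate anion by a primary allylic chloride, the standard entry to allylic sulfones.

Step 4
Reactants: 6 (2R,5R)-5-[(2E)-4-bromo-3-methylbut-2-en-1-yl]-2-tert-butyl-5-(propan-2-yl)-1,3-dioxolan-4-one; 9 methallyl phenyl sulfone
Product: 11 (2R,5R)-2-tert-butyl-5-[(2E)-3,6-dimethyl-5-(phenylsulfonyl)hepta-2,6-dien-1-yl]-5-(propan-2-yl)-1,3-dioxolan-4-one (both epimers at the sulfone carbon), via lithiated sulfone 10 (not isolated)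
Conditions: 9 (1.2 equiv), n-BuLi (1.15 equiv), THF, −78 °C; then 6, −78 → −40 °C
Reagents that add atoms: none
Why: α-Alkylation of a sulfonyl-stabilised allyl anion (Julia-type) by the primary allylic bromide forms C9–C10, and at −78 °C it should be much faster than addition to the hindered acylal carbonyl; the new sulfone centre is uncontrolled and inconsequential.

Step 5
Reactants: 11 (2R,5R)-2-tert-butyl-5-[(2E)-3,6-dimethyl-5-(phenylsulfonyl)hepta-2,6-dien-1-yl]-5-(propan-2-yl)-1,3-dioxolan-4-one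
Product: 13 (3R,5E)-6,9-dimethyl-8-(phenylsulfonyl)-3-(propan-2-yl)deca-5,9-dien-1-yn-3-ol, via dioxolan-4-ol lactol 12 (not isolated)
Conditions: iBu2AlH (1.2 equiv), CH2Cl2, −78 °C; then MeOH, K2CO3 (3 equiv), dimethyl (1-diazo-2-oxopropyl)phosphonate (3 equiv), −78 °C → rt
Reagents that add atoms: dimethyl (1-diazo-2-oxopropyl)phosphonate (Ohira–Bestmann reagent), COP(=O)(OC)C(=[N+]=[N-])C(C)=O
Why: One-pot partial reduction of the lactone followed by Ohira–Bestmann (Seyferth–Gilbert) homologation; in basic methanol the lactol opens to the α-hydroxy aldehyde with loss of pivalaldehyde, and the aldehyde is converted into the terminal alkyne (C5≡C6) without touching C4.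

Step 6
Reactants: 13 (3R,5E)-6,9-dimethyl-8-(phenylsulfonyl)-3-(propan-2-yl)deca-5,9-dien-1-yn-3-ol
Product: 14 triethyl{[(3R,5E)-6,9-dimethyl-8-(phenylsulfonyl)-3-(propan-2-yl)deca-5,9-dien-1-yn-3-yl]oxy}silane
Conditions: TESOTf (1.5 equiv), 2,6-lutidine (3 equiv), CH2Cl2, −78 → 0 °C
Reagents that add atoms: triethylsilyl trifluoromethanesulfonate, CC[Si](CC)(CC)OS(=O)(=O)C(F)(F)F
Why: Silyl triflate with a hindered base is the standard way to silylate a tertiary alcohol, and the ether blocks the propargylic hydroxyl for steps 9 and 10.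

Step 7
Reactants: 14 triethyl{[(3R,5E)-6,9-dimethyl-8-(phenylsulfonyl)-3-(propan-2-yl)deca-5,9-dien-1-yn-3-yl]oxy}silane
Product: 15 triethyl{[(3R)-4-methyl-3-({(2R,3R)-3-methyl-3-[3-methyl-2-(phenylsulfonyl)but-3-en-1-yl]oxiran-2-yl}methyl)pent-1-yn-3-yl]oxy}silane
Conditions: D-fructose-derived Shi ketone (0.3 equiv), Oxone (2KHSO5·KHSO4·K2SO4, 1.4 equiv), K2CO3 (5.8 equiv), Bu4NHSO4 (cat.), MeCN/CH2(OMe)2/aq. Na2B4O7–Na2(EDTA) buffer, 0 °C
Reagents that add atoms: Oxone (active oxidant potassium peroxymonosulfate), [K+].[O-]S(=O)(=O)OO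
Why: Shi asymmetric epoxidation, in which the chiral dioxirane should attack the electron-rich E-trisubstituted C1=C2 alkene through the spiro transition state to give the (2R,3R)-oxirane and so set C2 (R) under reagent control, while the alkyne and the sulfone-deactivated 1,1-disubstituted alkene should not react.

Step 8
Reactants: 16 4-hydroxybenzoic acid
Product: 18 4-[(tert-butyldimethylsilyl)oxy]benzoic acid, via bis-silylated ester 17 (not isolated)
Conditions: TBSCl (2.3 equiv), imidazole (4.6 equiv), DMF, rt; then THF/AcOH/H2O, rt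
Reagents that add atoms: tert-butyldimethylsilyl chloride, CC(C)(C)[Si](C)(C)Cl
Why: Exhaustive silylation followed by selective hydrolysis of the much more labile silyl ester leaves the phenol protected as its aryl silyl ether.

Step 9
Reactants: 15 epoxy alkyne (triethylsilyl ether); 18 4-[(tert-butyldimethylsilyl)oxy]benzoic acid
Product: 19 (1Z,3R)-4-methyl-3-({(2R,3R)-3-methyl-3-[3-methyl-2-(phenylsulfonyl)but-3-en-1-yl]oxiran-2-yl}methyl)-3-[(triethylsilyl)oxy]pent-1-en-1-yl 4-[(tert-butyldimethylsilyl)oxy]benzoate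
Conditions: 18 (1.2 equiv), Ru(η3-CH2C(CH3)CH2)2(Ph2P(CH2)4PPh2) (3 mol %), toluene, 60 °C
Reagents that add atoms: none
Why: Ruthenium-vinylidene (Dixneuf-type) anti-Markovnikov addition of a carboxylic acid to a terminal alkyne should place the aroyloxy group on the terminal carbon (C6) as the Z-enol ester under near-neutral conditions that the epoxide and silyl ethers are expected to survive.

Step 10
Reactants: 19 epoxy enol ester allyl sulfone
Product: 22 (1R,3R,3aS,4S,8aR)-1-hydroxy-6,8a-dimethyl-3-(propan-2-yl)-3-[(triethylsilyl)oxy]-1,2,3,3a,4,5,8,8a-octahydroazulen-4-yl 4-[(tert-butyldimethylsilyl)oxy]benzoate, via titanoxy C1 radical 20 (not isolated), via ring-A C6 radical 21 (not isolated)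
Conditions: Cp2TiCl2 (0.2 equiv), Mn dust (4 equiv), 2,4,6-collidine hydrochloride (3 equiv), THF, rt; 19 added by syringe pump over 6 h to 0.005 M
Reagents that add atoms: none
Why: Proposed new method: Cp2TiCl (trivalent titanium, regenerated by Mn and collidinium chloride) opens the C1–C2 epoxide by single-electron transfer to the tertiary β-titanoxy radical 20 with the C2–O bond and configuration retained; 20 closes ring A by 5-exo-trig addition to C5 of the enol ester, the α-aroyloxy radical 21 closes ring B by 7-endo-trig addition to the CH2 terminus (C7) of the allyl sulfone, and β-scission of PhSO2• (reduced to sulfinate by a second Cp2TiCl) leaves the C8=C9 bond. The closest known reaction types are titanocene-catalysed epoxy-polyene radical cyclisations, which include 7-endo-trig closures, and radical allyl transfer from allyl sulfones; a cascade relayed through an enol ester and ended by sulfonyl loss has no direct precedent. C5 should be controlled by C4 (the new C5–C6 bond trans to the larger isopropyl group, hence cis to both oxygens); C1 by the fact that the site cis to C6 is flanked by the C2–O–Ti and C6 groups and so should take the methyl rather than the sulfonyl-bearing chain, which gives the trans ring fusion; and C6 by a chair-like 7-endo transition state with C7 approaching anti to C4 and the aroyloxy group pseudo-equatorial, which gives H5 and H6 anti. The step needs 5-exo over 6-endo closure (favoured by the oxygen-stabilised C6 radical and the fully substituted C4 in the tether), bonding only at C7 (C9 is sp3, and the 6-exo mode would have to attack the methyl-bearing C8), and ring B closure faster than capture of 21 by titanium, which the low Cp2TiCl concentration and slow addition are meant to secure.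

Step 11
Reactants: 22 bicyclic C2 alcohol; 23 angelic acid ((2Z)-2-methylbut-2-enoic acid)
Product: 25 (1R,3R,3aS,4S,8aR)-4-({4-[(tert-butyldimethylsilyl)oxy]benzoyl}oxy)-6,8a-dimethyl-3-(propan-2-yl)-3-[(triethylsilyl)oxy]-1,2,3,3a,4,5,8,8a-octahydroazulen-1-yl (2Z)-2-methylbut-2-enoate, via angelic mixed anhydride 24 (not isolated)
Conditions: 23 (4 equiv), 2,4,6-trichlorobenzoyl chloride (4 equiv), Et3N (4 equiv), toluene, rt; then 22, toluene, 80 °C (no DMAP)
Reagents that add atoms: none
Why: Yamaguchi esterification through the mixed anhydride acylates the C2 oxygen with retention at C2, and leaving out a nucleophilic catalyst should avoid the addition–elimination pathway that isomerises angelates to tiglates.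

Step 12
Reactants: 25 bis-silylated angelate
Product: 26 (1R,3R,3aS,4S,8aR)-3-hydroxy-4-[(4-hydroxybenzoyl)oxy]-6,8a-dimethyl-3-(propan-2-yl)-1,2,3,3a,4,5,8,8a-octahydroazulen-1-yl (2Z)-2-methylbut-2-enoate (CNP0188626.1)
Conditions: HF·pyridine, pyridine/THF, 0 °C → rt
Reagents that add atoms: none
Why: Buffered fluoride desilylation should cleave the tertiary triethylsilyl ether and the aryl silyl ether together while leaving both esters, the angelate geometry and the ring alkene untouched.

## Compound list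

1 | (2R)-2-hydroxy-3-methylbutanoic acid | CC(C)[C@@H](O)C(=O)O | starting material
2 | pivalaldehyde (2,2-dimethylpropanal) | CC(C)(C)C=O | starting material
3 | (2R,5R)-2-tert-butyl-5-(propan-2-yl)-1,3-dioxolan-4-one (cis) | CC(C)[C@H]1O[C@@H](C(C)(C)C)OC1=O | intermediate
4 | (2E)-1,4-dibromo-2-methylbut-2-ene | BrC/C=C(\C)CBr | starting material
5 | lithium enolate of 3 (lithium (2R)-2-tert-butyl-5-(propan-2-yl)-1,3-dioxol-4-olate) | [Li+].CC(C)C1=C([O-])O[C@H](C(C)(C)C)O1 | intermediate (not isolated)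
6 | (2R,5R)-5-[(2E)-4-bromo-3-methylbut-2-en-1-yl]-2-tert-butyl-5-(propan-2-yl)-1,3-dioxolan-4-one | CC(C)[C@@]1(C/C=C(\C)CBr)O[C@@H](C(C)(C)C)OC1=O | intermediate
7 | 3-chloro-2-methylprop-1-ene (methallyl chloride) | CC(=C)CCl | starting material
8 | sodium benzenesulfinate | [Na+].[O-]S(=O)c1ccccc1 | starting material
9 | [(2-methylprop-2-en-1-yl)sulfonyl]benzene (methallyl phenyl sulfone) | CC(=C)CS(=O)(=O)c1ccccc1 | intermediate
10 | α-lithiated methallyl phenyl sulfone | [Li+].CC(=C)[CH-]S(=O)(=O)c1ccccc1 | intermediate (not isolated)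
11 | (2R,5R)-2-tert-butyl-5-[(2E)-3,6-dimethyl-5-(phenylsulfonyl)hepta-2,6-dien-1-yl]-5-(propan-2-yl)-1,3-dioxolan-4-one (epimers at the sulfone carbon) | CC(C)[C@@]1(C/C=C(\C)CC(C(C)=C)S(=O)(=O)c2ccccc2)O[C@@H](C(C)(C)C)OC1=O | intermediate
12 | (2R,5R)-2-tert-butyl-5-[(2E)-3,6-dimethyl-5-(phenylsulfonyl)hepta-2,6-dien-1-yl]-5-(propan-2-yl)-1,3-dioxolan-4-ol (lactol, anomers) | CC(C)[C@@]1(C/C=C(\C)CC(C(C)=C)S(=O)(=O)c2ccccc2)O[C@@H](C(C)(C)C)OC1O | intermediate (not isolated)
13 | (3R,5E)-6,9-dimethyl-8-(phenylsulfonyl)-3-(propan-2-yl)deca-5,9-dien-1-yn-3-ol | C#C[C@](O)(C(C)C)C/C=C(\C)CC(C(C)=C)S(=O)(=O)c1ccccc1 | intermediate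
14 | triethyl{[(3R,5E)-6,9-dimethyl-8-(phenylsulfonyl)-3-(propan-2-yl)deca-5,9-dien-1-yn-3-yl]oxy}silane | C#C[C@](O[Si](CC)(CC)CC)(C(C)C)C/C=C(\C)CC(C(C)=C)S(=O)(=O)c1ccccc1 | intermediate
15 | triethyl{[(3R)-4-methyl-3-({(2R,3R)-3-methyl-3-[3-methyl-2-(phenylsulfonyl)but-3-en-1-yl]oxiran-2-yl}methyl)pent-1-yn-3-yl]oxy}silane | C#C[C@](O[Si](CC)(CC)CC)(C(C)C)C[C@H]1O[C@]1(C)CC(C(C)=C)S(=O)(=O)c1ccccc1 | intermediate
16 | 4-hydroxybenzoic acid | OC(=O)c1ccc(O)cc1 | starting material
17 | tert-butyldimethylsilyl 4-[(tert-butyldimethylsilyl)oxy]benzoate | CC(C)(C)[Si](C)(C)OC(=O)c1ccc(O[Si](C)(C)C(C)(C)C)cc1 | intermediate (not isolated)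
18 | 4-[(tert-butyldimethylsilyl)oxy]benzoic acid | OC(=O)c1ccc(O[Si](C)(C)C(C)(C)C)cc1 | intermediate
19 | (1Z,3R)-4-methyl-3-({(2R,3R)-3-methyl-3-[3-methyl-2-(phenylsulfonyl)but-3-en-1-yl]oxiran-2-yl}methyl)-3-[(triethylsilyl)oxy]pent-1-en-1-yl 4-[(tert-butyldimethylsilyl)oxy]benzoate | CC(C)(C)[Si](C)(C)Oc1ccc(cc1)C(=O)O/C=C\[C@](O[Si](CC)(CC)CC)(C(C)C)C[C@H]1O[C@]1(C)CC(C(C)=C)S(=O)(=O)c1ccccc1 | intermediate
20 | open-chain tertiary C1 radical, C2 oxygen bound to Cp2TiCl (tetravalent titanium alkoxide) | Cl[Ti](O[C@H](C[C@@](O[Si](CC)(CC)CC)(C(C)C)/C=C\OC(=O)c1ccc(O[Si](C)(C)C(C)(C)C)cc1)[C](C)CC(C(C)=C)S(=O)(=O)c1ccccc1)(C1C=CC=C1)C1C=CC=C1 | intermediate (not isolated)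
21 | ring-A cyclopentane with the secondary α-aroyloxy radical at C6, C2 oxygen bound to Cp2TiCl | Cl[Ti](O[C@@H]1C[C@@](O[Si](CC)(CC)CC)(C(C)C)[C@H]([CH]OC(=O)c2ccc(O[Si](C)(C)C(C)(C)C)cc2)[C@@]1(C)CC(C(C)=C)S(=O)(=O)c1ccccc1)(C1C=CC=C1)C1C=CC=C1 | intermediate (not isolated)
22 | (1R,3R,3aS,4S,8aR)-1-hydroxy-6,8a-dimethyl-3-(propan-2-yl)-3-[(triethylsilyl)oxy]-1,2,3,3a,4,5,8,8a-octahydroazulen-4-yl 4-[(tert-butyldimethylsilyl)oxy]benzoate | O[C@@H]1C[C@@](O[Si](CC)(CC)CC)(C(C)C)[C@@H]2[C@@H](OC(=O)c3ccc(O[Si](C)(C)C(C)(C)C)cc3)CC(C)=CC[C@]21C | intermediate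
23 | angelic acid ((2Z)-2-methylbut-2-enoic acid) | C/C=C(/C)C(=O)O | starting material
24 | (2Z)-2-methylbut-2-enoic 2,4,6-trichlorobenzoic anhydride | C/C=C(/C)C(=O)OC(=O)c1c(Cl)cc(Cl)cc1Cl | intermediate (not isolated)
25 | (1R,3R,3aS,4S,8aR)-4-({4-[(tert-butyldimethylsilyl)oxy]benzoyl}oxy)-6,8a-dimethyl-3-(propan-2-yl)-3-[(triethylsilyl)oxy]-1,2,3,3a,4,5,8,8a-octahydroazulen-1-yl (2Z)-2-methylbut-2-enoate | C/C=C(/C)C(=O)O[C@@H]1C[C@@](O[Si](CC)(CC)CC)(C(C)C)[C@@H]2[C@@H](OC(=O)c3ccc(O[Si](C)(C)C(C)(C)C)cc3)CC(C)=CC[C@]21C | intermediate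
26 | (1R,3R,3aS,4S,8aR)-3-hydroxy-4-[(4-hydroxybenzoyl)oxy]-6,8a-dimethyl-3-(propan-2-yl)-1,2,3,3a,4,5,8,8a-octahydroazulen-1-yl (2Z)-2-methylbut-2-enoate (CNP0188626.1) | C/C=C(/C)C(=O)O[C@@H]1C[C@@](O)(C(C)C)[C@@H]2[C@@H](OC(=O)c3ccc(O)cc3)CC(C)=CC[C@]21C | target

## Step count and risks

Total step count: 12. Longest linear sequence: 10 (steps 1, 2, 4, 5, 6, 7, 9, 10, 11, 12).

Most likely to fail:

1. Step 10 (Proposed new method). The secondary α-aroyloxy radical formed after ring A closure may be captured by Cp2TiCl, or may take a hydrogen atom from THF or from the allylic C9–H by 1,5-transfer, faster than it closes ring B, so that the cascade stops at the monocyclic stage; the facial selectivity of the 5-exo closure at C5 may also be lower than argued. Fallback, built from established tin radical reactions (halogen-atom abstraction by stannyl radicals, tandem radical cyclisation, addition–fragmentation on allyl sulfones with a ditin as chain carrier): setting out from 19, anhydrous MgBr2·OEt2 (Et2O, −20 °C) would open the epoxide with bromide at the tertiary carbon to give the bromohydrin F1. Irradiation of F1 with (Bu3Sn)2 in dilute benzene at 80 °C would then run the two ring closures as an atom-transfer chain in a medium that holds neither a metal reductant nor a good hydrogen donor: Bu3Sn• abstracts bromine, the C1 radical closes ring A, the C6 radical adds to C7, and the expelled PhSO2• is taken up by the ditin. This returns to the route at 22.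

2. Step 9. The carboxylic acid may open the acid-sensitive trisubstituted epoxide at 60 °C, or the addition at the hindered alkyne may lose its anti-Markovnikov sense. Fallback: setting out from 15, Cp2ZrHCl-catalysed hydroboration with pinacolborane (CH2Cl2, rt) would give the (E)-alkenyl boronate F2. Oxidative coupling of F2 with 18 mediated by Cu(OAc)2 (divalent copper, Chan–Lam type; Et3N, molecular sieves, air, rt) would give the (E)-enol ester F3, the geometric isomer of 19. F3 would be taken through step 10, where the alkene geometry is erased, and the route is rejoined at 22.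

3. Step 11. Acylation of the neopentyl-type C2 hydroxyl may be slow, and forcing it may isomerise the angeloyl group from Z to E or move the aroyl group from the C6 oxygen to the C2 oxygen. Fallback: setting out from 22, esterification with the small, linear but-2-ynoic acid (DCC, DMAP, CH2Cl2) would give the but-2-ynoate F4. Syn-hydrostannation with Bu3SnH catalysed by Pd(PPh3)4 (THF, 0 °C) should put tin α to the carbonyl and give the (E)-2-(tributylstannyl)but-2-enoate F5. Stille methylation with retention (CH3I, Pd2(dba)3, P(2-furyl)3, CuI, DMF) would give the angelate and return to the route at 25.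

## Further compounds

F1 | step 10 | (1Z,3R)-3-[(2R)-3-bromo-2-hydroxy-3,6-dimethyl-5-(phenylsulfonyl)hept-6-en-1-yl]-4-methyl-3-[(triethylsilyl)oxy]pent-1-en-1-yl 4-[(tert-butyldimethylsilyl)oxy]benzoate (bromohydrin) | CC(C)(C)[Si](C)(C)Oc1ccc(cc1)C(=O)O/C=C\[C@](O[Si](CC)(CC)CC)(C(C)C)C[C@@H](O)C(C)(Br)CC(C(C)=C)S(=O)(=O)c1ccccc1
F2 | step 9 | 2-[(1E,3R)-4-methyl-3-({(2R,3R)-3-methyl-3-[3-methyl-2-(phenylsulfonyl)but-3-en-1-yl]oxiran-2-yl}methyl)-3-[(triethylsilyl)oxy]pent-1-en-1-yl]-4,4,5,5-tetramethyl-1,3,2-dioxaborolane | CC1(C)OB(/C=C/[C@](O[Si](CC)(CC)CC)(C(C)C)C[C@H]2O[C@]2(C)CC(C(C)=C)S(=O)(=O)c2ccccc2)OC1(C)C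
F3 | step 9 | (1E,3R)-4-methyl-3-({(2R,3R)-3-methyl-3-[3-methyl-2-(phenylsulfonyl)but-3-en-1-yl]oxiran-2-yl}methyl)-3-[(triethylsilyl)oxy]pent-1-en-1-yl 4-[(tert-butyldimethylsilyl)oxy]benzoate | CC(C)(C)[Si](C)(C)Oc1ccc(cc1)C(=O)O/C=C/[C@](O[Si](CC)(CC)CC)(C(C)C)C[C@H]1O[C@]1(C)CC(C(C)=C)S(=O)(=O)c1ccccc1
F4 | step 11 | (1R,3R,3aS,4S,8aR)-1-(but-2-ynoyloxy)-6,8a-dimethyl-3-(propan-2-yl)-3-[(triethylsilyl)oxy]-1,2,3,3a,4,5,8,8a-octahydroazulen-4-yl 4-[(tert-butyldimethylsilyl)oxy]benzoate | CC#CC(=O)O[C@@H]1C[C@@](O[Si](CC)(CC)CC)(C(C)C)[C@@H]2[C@@H](OC(=O)c3ccc(O[Si](C)(C)C(C)(C)C)cc3)CC(C)=CC[C@]21C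
F5 | step 11 | (1R,3R,3aS,4S,8aR)-4-({4-[(tert-butyldimethylsilyl)oxy]benzoyl}oxy)-6,8a-dimethyl-3-(propan-2-yl)-3-[(triethylsilyl)oxy]-1,2,3,3a,4,5,8,8a-octahydroazulen-1-yl (2E)-2-(tributylstannyl)but-2-enoate | C/C=C(/[Sn](CCCC)(CCCC)CCCC)C(=O)O[C@@H]1C[C@@](O[Si](CC)(CC)CC)(C(C)C)[C@@H]2[C@@H](OC(=O)c3ccc(O[Si](C)(C)C(C)(C)C)cc3)CC(C)=CC[C@]21C
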